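## Retrosynthetic overview

1. Numbering: unprimed atoms belong to the chroman unit without C-methyl, primed atoms to the 6'-methylchroman unit. 13 ⇒ 12 (C6–Br as a temporary blocking group) ⇒ retro-hetero-Diels–Alder cut of O1–C2 and C3–C4, giving o-quinone methide 11 (from benzylic alcohol 9) and styrene 10.
2. Enabling feature: O1–C8a–C4a–C4 lies on a phloroglucinol-type benzo ring. C4a is ortho to the C8a oxygen and to C5–OMe and para to C7–OH, so a C4 carbinol ionises readily to the methide. C2–C3 with its phenyl group is simply styrene, and C5 is capped as OMe, so only one chroman can form.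
3. 9 ⇐ aldehyde 8 ⇐ biomimetic methide/Friedel–Crafts union at the C8–CH2–C8' bridge. The partners are Mannich base 6 (from aldehyde 4) and flavan 3, whose C8' is the only free carbon of its benzo ring.
4. 3 ⇐ two-stage dearomatisation of the commercial flavylium salt 1: hydride to C4', then asymmetric hydrogenation of C2'=C3' sets C2'.
5. Ring order: the four benzene rings and the O1' heterocycle are bought (the latter as a pyrylium ring). The dihydropyran O1–C2–C3–C4–C4a–C8a is the only ring built, and it closes last, in step 7.

Key step: step 7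

The catalyst enantiomers in steps 2 and 7 (and where they are reused in the fallbacks) are chosen to deliver the 2S configuration. A model run shows the sense in each case.

Remark: 1, 4 and 10 are catalogue chemicals. Compound 1 is a perchlorate salt and is handled on a small scale.

## Route

Step 1
Reactants: 1 dracorhodin perchlorate (7-hydroxy-5-methoxy-6-methyl-2-phenylchromenylium perchlorate)
Product: 2 5-methoxy-6-methyl-2-phenyl-4H-chromen-7-ol
Conditions: NaBH4 (2 equiv), MeCN–THF, 0 °C; pH 7 buffer
Reagents that add atoms: none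
Why: Hydride reduction of a flavylium (benzopyrylium) salt, in which hydride should add to the unsubstituted, sterically open C4' rather than to the phenyl-bearing C2', dearomatising the pyrylium ring to the 2-aryl enol ether without creating a stereocentre.

Step 2
Reactants: 2 5-methoxy-6-methyl-2-phenyl-4H-chromen-7-ol
Product: 3 (2S)-5-methoxy-6-methyl-2-phenylchroman-7-ol
Conditions: [Ir(cod)(tBu-PHOX)]BArF (1 mol%, enantiomer chosen for the 2S configuration), H2 (50 bar), CH2Cl2, rt
Reagents that add atoms: none
Why: Iridium–N,P-catalysed asymmetric hydrogenation of a 2-aryl-4H-chromene, a known substrate class for this catalyst type, in which C2' is set by catalyst-controlled delivery of H2 to one face of the trisubstituted enol ether C2'=C3'.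

Step 3
Reactants: 4 2,4-dihydroxy-6-methoxybenzaldehyde
Product: 5 3-[(dimethylamino)methyl]-2,4-dihydroxy-6-methoxybenzaldehyde
Conditions: aq. CH2O (1.0 equiv), aq. Me2NH (1.05 equiv), EtOH, 0 °C to rt
Reagents that add atoms: formaldehyde, C=O; dimethylamine, CNC
Why: Phenol Mannich reaction in which, as with 2,4-dihydroxyaryl carbonyl compounds in general, the iminium ion should go to the carbon flanked by the two hydroxyls (less hindered than the carbon next to OMe), while one equivalent of reagent limits double aminomethylation.

Step 4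
Reactants: 5 3-[(dimethylamino)methyl]-2,4-dihydroxy-6-methoxybenzaldehyde
Product: 6 3-bromo-5-[(dimethylamino)methyl]-4,6-dihydroxy-2-methoxybenzaldehyde
Conditions: Br2 (1.0 equiv), NaOAc, AcOH, 10 °C; then aq. NaHCO3
Reagents that add atoms: bromine, BrBr
Why: Electrophilic aromatic bromination at the only remaining ring C–H (ortho to OH and OMe, para to OH), with the amine kept protonated in AcOH, installs the removable blocking group at the future C6.

Step 5
Reactants: 3 (2S)-5-methoxy-6-methyl-2-phenylchroman-7-ol; 6 3-bromo-5-[(dimethylamino)methyl]-4,6-dihydroxy-2-methoxybenzaldehyde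
Product: 8 3-bromo-4,6-dihydroxy-5-{[(2S)-7-hydroxy-5-methoxy-6-methyl-2-phenylchroman-8-yl]methyl}-2-methoxybenzaldehyde, via bromoformyl o-quinone methide 7 (not isolated)
Conditions: 3 (1.0 equiv), 6 (1.2 equiv), 1,4-dioxane, 100 °C, N2 sweep
Reagents that add atoms: none
Why: Thermal loss of dimethylamine from the phenolic Mannich base gives 7, which C8' of 3 captures in a Friedel–Crafts-type conjugate addition, the established way to unsymmetrical methylene-bridged phloroglucinol dimers; neither partner has another free nucleophilic ring carbon, and C2' is not touched.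

Step 6
Reactants: 8 3-bromo-4,6-dihydroxy-5-{[(2S)-7-hydroxy-5-methoxy-6-methyl-2-phenylchroman-8-yl]methyl}-2-methoxybenzaldehyde
Product: 9 (2S)-8-[3-bromo-2,6-dihydroxy-5-(hydroxymethyl)-4-methoxybenzyl]-5-methoxy-6-methyl-2-phenylchroman-7-ol
Conditions: NaBH4 (4 equiv), THF–EtOH, 0 °C; pH 7 buffer; used without chromatography
Reagents that add atoms: none
Why: Borohydride reduction of a salicylaldehyde to the o-hydroxybenzyl alcohol, where low temperature and a neutral quench should prevent premature loss of hydroxide and over-reduction to the methyl compound.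

Step 7
Reactants: 9 (2S)-8-[3-bromo-2,6-dihydroxy-5-(hydroxymethyl)-4-methoxybenzyl]-5-methoxy-6-methyl-2-phenylchroman-7-ol; 10 styrene
Product: 12 (2S)-6-bromo-8-{[(2S)-7-hydroxy-5-methoxy-6-methyl-2-phenylchroman-8-yl]methyl}-5-methoxy-2-phenylchroman-7-ol, via flavanylmethyl o-quinone methide 11 (not isolated)
Conditions: 3,3'-bis(2,4,6-triisopropylphenyl)-BINOL N-triflylphosphoramide (10 mol%, the enantiomer that gives 2S), styrene (10 equiv), 5 Å MS, CH2Cl2, −30 °C, slow addition of 9
Reagents that add atoms: none
Why: Proposed new method: the chiral N-triflylphosphoramide protonates the C4 carbinol of 9, water leaves under the push of the C8a and C7 hydroxyls and of C5–OMe, and methide 11 stays bound to the chiral anion by a hydrogen bond (ion pair) at its C8a oxygen. Styrene then adds in an inverse-electron-demand, asynchronous hetero-Diels–Alder reaction, its CH2 terminus to C4 and its benzylic carbon to O1, so the dihydropyran ring is closed in an intermolecular [4+2] mode (bonds C3–C4 and C2–O1) and the benzo ring regains aromaticity. The closest known reaction type is the enantioselective, phosphoramide-catalysed [4+2] cycloaddition of styrenes with o-quinone methides generated from o-hydroxybenzhydryl alcohols, which gives 2,4-diarylchromans; new here is a methide whose terminus bears no substituent, so that C2 is the only stereocentre formed. C2 is set by the catalyst: its 3,3'-aryl groups shield one face of bound 11 and hold the phenyl group of styrene endo over the methide ring, while the remote C2' centre should have little influence, so that a minor (2R,2'S) product would be a separable diastereomer. Regioselectivity (phenyl at C2) follows from the match of the electrophilic C4 with the styrene terminus and of O1 with the developing benzylic cation, and only the oxygen at C8a can close a six-membered ring because C5 carries OMe and C7–OH is para to C4a. Chemoselectivity over Friedel–Crafts self-alkylation, the usual fate of phloroglucinol-type methides, is secured by the substrate itself, since C6 carries Br and every carbon of both electron-rich benzo rings is substituted, and slow addition of 9 to excess styrene suppresses dimerisation of 11.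

Step 8
Reactants: 12 (2S)-6-bromo-8-{[(2S)-7-hydroxy-5-methoxy-6-methyl-2-phenylchroman-8-yl]methyl}-5-methoxy-2-phenylchroman-7-ol
Product: 13 (2S)-8-{[(2S)-7-hydroxy-5-methoxy-6-methyl-2-phenylchroman-8-yl]methyl}-5-methoxy-2-phenylchroman-7-ol (CNP0114750.1)
Conditions: H2 (1 atm), 10% Pd/C, NaOAc, EtOAc–MeOH, rt
Reagents that add atoms: none
Why: Catalytic hydrodehalogenation of the aryl bromide under buffered, low-pressure conditions should leave the two benzylic C–O bonds at C2 and C2' and both stereocentres untouched.

## Compound list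

1 | dracorhodin perchlorate (7-hydroxy-5-methoxy-6-methyl-2-phenylchromenylium perchlorate) | COc1c(C)c(O)cc2[o+]c(-c3ccccc3)ccc12.[O-]Cl(=O)(=O)=O | starting material
2 | 5-methoxy-6-methyl-2-phenyl-4H-chromen-7-ol | COc1c(C)c(O)cc2OC(c3ccccc3)=CCc12 | intermediate
3 | (2S)-5-methoxy-6-methyl-2-phenylchroman-7-ol | COc1c(C)c(O)cc2O[C@H](c3ccccc3)CCc12 | intermediate
4 | 2,4-dihydroxy-6-methoxybenzaldehyde | COc1cc(O)cc(O)c1C=O | starting material
5 | 3-[(dimethylamino)methyl]-2,4-dihydroxy-6-methoxybenzaldehyde | COc1cc(O)c(CN(C)C)c(O)c1C=O | intermediate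
6 | 3-bromo-5-[(dimethylamino)methyl]-4,6-dihydroxy-2-methoxybenzaldehyde | COc1c(Br)c(O)c(CN(C)C)c(O)c1C=O | intermediate
7 | bromoformyl o-quinone methide (3-bromo-6-hydroxy-2-methoxy-5-methylidene-4-oxocyclohexa-1,6... drawn as 5-methylidene-4-oxo dienal tautomer of 6 minus Me2NH) | C=C1C(=O)C(Br)=C(OC)C(C=O)=C1O | intermediate
8 | 3-bromo-4,6-dihydroxy-5-{[(2S)-7-hydroxy-5-methoxy-6-methyl-2-phenylchroman-8-yl]methyl}-2-methoxybenzaldehyde | COc1c(Br)c(O)c(Cc2c(O)c(C)c(OC)c3c2O[C@H](c2ccccc2)CC3)c(O)c1C=O | intermediate
9 | (2S)-8-[3-bromo-2,6-dihydroxy-5-(hydroxymethyl)-4-methoxybenzyl]-5-methoxy-6-methyl-2-phenylchroman-7-ol | COc1c(Br)c(O)c(Cc2c(O)c(C)c(OC)c3c2O[C@H](c2ccccc2)CC3)c(O)c1CO | intermediate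
10 | styrene | C=Cc1ccccc1 | starting material
11 | flavanylmethyl o-quinone methide (9 minus water; C4=C4a exocyclic methylene, C8a=O) | C=C1C(=O)C(Cc2c(O)c(C)c(OC)c3c2O[C@H](c2ccccc2)CC3)=C(O)C(Br)=C1OC | intermediate
12 | (2S)-6-bromo-8-{[(2S)-7-hydroxy-5-methoxy-6-methyl-2-phenylchroman-8-yl]methyl}-5-methoxy-2-phenylchroman-7-ol | COc1c(Br)c(O)c(Cc2c(O)c(C)c(OC)c3c2O[C@H](c2ccccc2)CC3)c2c1CC[C@@H](c1ccccc1)O2 | intermediate
13 | (2S)-8-{[(2S)-7-hydroxy-5-methoxy-6-methyl-2-phenylchroman-8-yl]methyl}-5-methoxy-2-phenylchroman-7-ol | COc1cc(O)c(Cc2c(O)c(C)c(OC)c3c2O[C@H](c2ccccc2)CC3)c2c1CC[C@@H](c1ccccc1)O2 | target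

## Step count and risks

Total step count: 8.
Longest linear sequence: 6 (steps 1, 2, 5, 6, 7, 8, or equally steps 3, 4, 5, 6, 7, 8).

**Step 7 (Proposed new method).**
- Risks:
  - The catalyst may discriminate poorly between the faces at a methide terminus that bears no substituent.
  - Addition of the weakly nucleophilic styrene may be slow, so that the methide decays by dimerisation or reversible re-addition of water and phenols.
  - The acid may oligomerise styrene.
- Fallback with known chemistry: it sets out from 8 and comes back at 12.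
  - Acid-catalysed aldol condensation and cyclodehydration of 8 with acetophenone (HCl gas, EtOAc–AcOH, 0 °C to rt) closes the same ring as the 6-bromo-8-(flavanylmethyl)flavylium chloride F1.
  - NaBH4 in MeCN–THF adds hydride at C4 to give the 2-phenyl-4H-chromene F2.
  - Iridium–N,P asymmetric hydrogenation under the conditions of step 2 sets C2 and delivers 12.

**Step 3.**
- Risk: regiocontrol may be lost, with aminomethylation next to the methoxy group or at both free ring carbons.
- Fallback: it sets out from 4 and comes back at 5.
  - Both hydroxyls are protected (MOMCl, i-Pr2NEt, then NaH/MOMCl) to give 2-methoxy-4,6-bis(methoxymethoxy)benzaldehyde F3.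
  - The formyl group is masked with N,N'-dimethylethylenediamine (toluene, reflux) as the 1,3-dimethylimidazolidine F4.
  - Directed ortho-metalation (n-BuLi, THF, −20 °C) takes place at the carbon between the two OMOM groups, the strongest cooperative site. Quenching with N,N-dimethylmethyleneiminium iodide gives the aminomethylated imidazolidine F5.
  - Methanolic HCl removes the aminal and both MOM groups to give 5.

**Step 2.**
- Risks:
  - Iridium hydride species may protonate or oligomerise the enol ether.
  - The free phenol may inhibit the catalyst.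
  - Face selectivity may be insufficient.
- Fallback: it sets out from 2 and comes back at 3.
  - Mild aqueous acid (1 M HCl, THF, rt) hydrolyses the enol ether to 3-(4,6-dihydroxy-2-methoxy-3-methylphenyl)-1-phenylpropan-1-one F6.
  - Ru–TsDPEN asymmetric transfer hydrogenation (RuCl[(R,R)-TsDPEN](p-cymene), HCO2H–Et3N) gives (1R)-3-(4,6-dihydroxy-2-methoxy-3-methylphenyl)-1-phenylpropan-1-ol F7.
  - Intramolecular Mitsunobu etherification (PPh3, DIAD, THF, 0 °C, high dilution) closes O1'–C2' with inversion to give 3. Only the phenol ortho to the chain can reach the carbinol.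

Further compounds
F1 | step 7 | 6-bromo-7-hydroxy-8-{[(2S)-7-hydroxy-5-methoxy-6-methyl-2-phenylchroman-8-yl]methyl}-5-methoxy-2-phenylchromenylium chloride | COc1c(Br)c(O)c(Cc2c(O)c(C)c(OC)c3c2O[C@H](c2ccccc2)CC3)c2[o+]c(-c3ccccc3)ccc12.[Cl-]
F2 | step 7 | 6-bromo-8-{[(2S)-7-hydroxy-5-methoxy-6-methyl-2-phenylchroman-8-yl]methyl}-5-methoxy-2-phenyl-4H-chromen-7-ol | COc1c(Br)c(O)c(Cc2c(O)c(C)c(OC)c3c2O[C@H](c2ccccc2)CC3)c2OC(c3ccccc3)=CCc12
F3 | step 3 | 2-methoxy-4,6-bis(methoxymethoxy)benzaldehyde | COCOc1cc(OC)c(C=O)c(OCOC)c1
F4 | step 3 | 2-[2-methoxy-4,6-bis(methoxymethoxy)phenyl]-1,3-dimethylimidazolidine | COCOc1cc(OC)c(C2N(C)CCN2C)c(OCOC)c1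
F5 | step 3 | 1-[3-(1,3-dimethylimidazolidin-2-yl)-4-methoxy-2,6-bis(methoxymethoxy)phenyl]-N,N-dimethylmethanamine | COCOc1cc(OC)c(C2N(C)CCN2C)c(OCOC)c1CN(C)C
F6 | step 2 | 3-(4,6-dihydroxy-2-methoxy-3-methylphenyl)-1-phenylpropan-1-one | COc1c(C)c(O)cc(O)c1CCC(=O)c1ccccc1
F7 | step 2 | (1R)-3-(4,6-dihydroxy-2-methoxy-3-methylphenyl)-1-phenylpropan-1-ol | COc1c(C)c(O)cc(O)c1CC[C@@H](O)c1ccccc1
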